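The constants of this flask are not given, so you read one off the runs before you forecast anything.

| flask | starting material | partner | catalyst | time |
|---|---|---|---|---|
| midnight | 300 mM | 360 mM | 6.00 mM |  |
| summer | 150 mM | 210 mM | 6.00 mM |  |
| noon | 300 mM | 180 mM | 6.00 mM |  |
| winter | 900 mM | 360 mM | 6.00 mM |  |
| spring | 300 mM | 360 mM | 6.00 mM | 56 min |

| run | time / min | [target] / mM |
|---|---|---|
| midnight run | 0.38 | 5.8 |
| midnight run | 0.84 | 10.5 |
| midnight run | 1.9 | 28.8 |
| midnight run | 4.2 | 66.5 |
| midnight run | 9.4 | 124.2 |
| summer run | 0.38 | 3.2 |
| summer run | 0.84 | 6.4 |
| summer run | 1.9 | 13.5 |
| summer run | 4.2 | 30.3 |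
| summer run | 9.4 | 55.8 |
| noon run | 0.38 | 2.3 |
| noon run | 0.84 | 6.1 |
| noon run | 1.9 | 14.2 |
| noon run | 4.2 | 32.3 |
| noon run | 9.4 | 67.4 |
| winter run | 0.38 | 5.5 |
| winter run | 0.84 | 15.7 |
| winter run | 1.9 | 51.1 |
| winter run | 4.2 | 142.8 |
| winter run | 9.4 | 266.6 |

(standard deviation of a reading: 0.9 mM)

1. reaction order in [starting material] at the outset, round the charge of the midnight run, defined at two percent of the starting material turned into target (one fixed amount of target, the same in the runs compared)
2. reaction order in [partner] at the outset, round the charge of the midnight run, defined at two percent of the starting material turned into target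
3. target in the spring run at 56 min, as a share of the starting material charged

- Overall: starting material + partner -> target, with catalyst as catalyst.
- Constant volume, constant temperature.
- What is held in complexes is read along with the free species.
- "The second partner" is partner.
- An order is taken over about fifteen percent of the charge, up and down.

Take the mean rate up to the third reading. The noon run, with less partner than the midnight run, gives 7.47 mM min⁻¹, and the midnight run gives 15.2 mM min⁻¹. The winter run, with more starting material than the midnight run, gives 26.9 mM min⁻¹. As orders, my estimates are:

order in partner ≈ 1.02

order in starting material ≈ 0.522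

The second is rough: by then the winter run has made more target than the midnight run. Still, it is low. So I suppose that binding is fast: the catalyst sits bound to starting material (its resting state), and the partner empties it. Then I carry one constant: the turnover constant κ, the rate divided by c(catalyst) and c(partner). In the midnight run, c(partner) averages 346 mM over that span, so:

κ = 15.2 mM min⁻¹ / (6.00 mM × 346 mM) = 7.31 L mol⁻¹ min⁻¹

Next comes the clock on the partner:

τ = 1 / (κ × c(catalyst)) = 22.8 min

Carry it to a later reading of the midnight run, at 9.4 min. It gives 122 mM, and the reading is 124.2 mM.

Now the spring run. With less starting material than partner in the spring run, starting material is the limiting reagent, so the clock meets its charge at: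

τ × ln(c(partner) / (c(partner) − c(starting material))) = 40.9 min

That is earlier than 56 min. So I commit to nearly all of the starting material as target.

The forecast differs from my number. It gives 0.25 (−0.1 to 0.6) and 1 (0.8 to 1.2) for the orders, and 86 % (72 % to 94 %) for the spring run. Its ground for the last is to “integrate second-order kinetics”.

The flask gives 0.30 and 0.82 for the orders, and 49.3 % for the spring run.

    catalyst + starting material → catalyst-substrate complex (37.80 L mol⁻¹ min⁻¹)
    catalyst-substrate complex + partner → target + catalyst (8.400 L mol⁻¹ min⁻¹)
    starting material → decomposed substrate (0.1134 min⁻¹)
    starting material + partner + target → 2 target (2.106 L² mol⁻² min⁻¹)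

My weak link was a starting material that waits. In the noon run, κ gives 7.89 mM min⁻¹ on the charge of partner, and the simulated early rate is 8.2 mM min⁻¹. In the spring run, κ on the mean partner of the midnight run's first 9.4 min gives 13.1 mM min⁻¹, while decomposition starts at 34.0 mM min⁻¹. Letting both draw on the charge gives:

target = (rate / k3) × ln(1 + k3 × c(starting material) / rate) = 148 mM

In the spring run, target formation and decomposition ran side by side while starting material was there, and in this reckoning starting material reaches zero near 11.3 min. At 56 min, 212 mM of partner stood unused, and target stood at 49.3 %.

(The data were generated by integration for an exercise; noise was put on by code.)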